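## Retrosynthetic overview

- The target is cut at the E‑CH=CH bond by cross‑metathesis into fragment A (a C15 tertiary vinyl carbinol) and fragment B (a C11 allyl‑1,2‑dioxane propanoic acid).
- Fragment A comes from Sharpless epoxidation and reductive opening of an E‑allylic alcohol, itself made by B‑alkyl Suzuki coupling of 2,6,6‑trimethylcyclohexenyl triflate (from 2‑methylcyclohexanone) with a C6 dienyl borane.
- Fragment B: the dioxane is closed by 6‑exo SN2 attack of a tertiary hydroperoxide on a secondary mesylate. The hydroperoxide comes from inversion opening of a chiral oxetane with H2O2, the oxetane from Sharpless epoxidation and hydride opening, and the CH–CH(CH3) pair from Brown crotylboration.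
- Ring order: the cyclohexene is carried in from the start; an oxirane and an oxetane are transient; the 1,2‑dioxane is the only ring built, and it is closed before the coupling.

Assumption: (2E)‑3‑methylpent‑2‑en‑4‑yn‑1‑ol is bought as the pure E isomer, and 2‑methylcyclohexanone is used racemic because its stereocentre is erased.

## Route

**Fragment A**

Step 1
Reactants: 1 2-methylcyclohexanone (racemic)
Product: 3 2,6-dimethylcyclohexanone (cis/trans mixture), via lithium 6-methylcyclohex-1-en-1-olate 2 (not isolated)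
Conditions: LiN(iPr)2 (1.05 equiv), THF, −78 °C; MeI, −78 → 0 °C
Reagents that add atoms: iodomethane, CI; LiN(iPr)2, [Li+].CC(C)[N-]C(C)C (lithium stays in intermediate 2 only)
Why: Kinetic enolate alkylation, in which the amide base removes the less hindered C6 proton at −78 °C and MeI C‑methylates there; the stereocentres do not matter because they are erased by step 3.

Step 2
Reactants: 3 2,6-dimethylcyclohexanone
Product: 5 2,2,6-trimethylcyclohexanone (racemic), via lithium 2,6-dimethylcyclohex-1-en-1-olate 4 (not isolated)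
Conditions: LiN(iPr)2 (1.1 equiv), THF, −78 → 0 °C; MeI (1.2 equiv), 0 °C → rt
Reagents that add atoms: iodomethane, CI; LiN(iPr)2, [Li+].CC(C)[N-]C(C)C (lithium stays in intermediate 4 only)
Why: Enolate alkylation in which only the tetrasubstituted enolate can form, so methylation builds the gem‑dimethyl carbon and one equivalent of base limits a fourth methylation.

Step 3
Reactants: 5 2,2,6-trimethylcyclohexanone
Product: 7 2,6,6-trimethylcyclohex-1-en-1-yl trifluoromethanesulfonate, via lithium 2,6,6-trimethylcyclohex-1-en-1-olate 6 (not isolated)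
Conditions: LiN(iPr)2, THF, −78 → 0 °C; PhNTf2, 0 °C → rt
Reagents that add atoms: N-phenylbis(trifluoromethanesulfonimide), O=S(=O)(N(c1ccccc1)S(=O)(=O)C(F)(F)F)C(F)(F)F; LiN(iPr)2, [Li+].CC(C)[N-]C(C)C (lithium stays in intermediate 6 only)
Why: Enol triflate formation, where the single remaining α‑hydrogen allows only one enolate and PhNTf2 sulfonylates it on oxygen to give the tetrasubstituted vinyl triflate.

Step 4
Reactants: 8 (2E)-3-methylpent-2-en-4-yn-1-ol
Product: 9 tert-butyldimethyl{[(2E)-3-methylpent-2-en-4-yn-1-yl]oxy}silane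
Conditions: TBSCl, imidazole, DMF, rt
Reagents that add atoms: tert-butyldimethylsilyl chloride, CC(C)(C)[Si](C)(C)Cl
Why: Silyl ether protection of the primary alcohol so that it neither consumes borane nor interferes in the coupling.

Step 5
Reactants: 9 tert-butyldimethyl{[(2E)-3-methylpent-2-en-4-yn-1-yl]oxy}silane
Product: 10 tert-butyldimethyl{[(2E)-3-methylpenta-2,4-dien-1-yl]oxy}silane
Conditions: H2 (1 atm, 1 equiv uptake), Pd on CaCO3 poisoned with Pb(OAc)2, quinoline, hexane, rt
Reagents that add atoms: none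
Why: Lindlar semihydrogenation, in which the poisoned catalyst reduces the terminal alkyne to the vinyl group and leaves the trisubstituted E alkene untouched.

Step 6
Reactants: 10 tert-butyldimethyl{[(2E)-3-methylpenta-2,4-dien-1-yl]oxy}silane; 7 2,6,6-trimethylcyclohex-1-en-1-yl trifluoromethanesulfonate
Product: 12 tert-butyldimethyl{[(2E)-3-methyl-5-(2,6,6-trimethylcyclohex-1-en-1-yl)pent-2-en-1-yl]oxy}silane, via alkyl-9-BBN adduct 11 (not isolated)
Conditions: 9-BBN (1.1 equiv), THF, 0 °C → rt; then 7, PdCl2(dppf) (5 mol %), AsPh3 (10 mol %), Cs2CO3, DMF/THF/H2O, 50 °C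
Reagents that add atoms: 9-borabicyclo[3.3.1]nonane, B1C2CCCC1CCC2 (its boron unit stays in intermediate 11 only)
Why: Hydroboration followed by B‑alkyl Suzuki–Miyaura coupling, in which 9‑BBN adds only to the terminal vinyl with boron at the chain end and the primary alkylborane couples with the vinyl triflate with the E alkene retained.

Step 7
Reactants: 12 tert-butyldimethyl{[(2E)-3-methyl-5-(2,6,6-trimethylcyclohex-1-en-1-yl)pent-2-en-1-yl]oxy}silane
Product: 13 (2E)-3-methyl-5-(2,6,6-trimethylcyclohex-1-en-1-yl)pent-2-en-1-ol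
Conditions: Bu4NF, THF, 0 °C → rt
Reagents that add atoms: none
Why: Fluoride‑mediated desilylation driven by the strong Si–F bond, freeing the allylic alcohol needed to direct the epoxidation.

Step 8
Reactants: 13 (2E)-3-methyl-5-(2,6,6-trimethylcyclohex-1-en-1-yl)pent-2-en-1-ol
Product: 14 {(2S,3S)-3-methyl-3-[2-(2,6,6-trimethylcyclohex-1-en-1-yl)ethyl]oxiran-2-yl}methanol
Conditions: Ti(OiPr)4 (10 mol %), L-(+)-diethyl tartrate (12 mol %), t-BuOOH (2 equiv), 4 Å sieves, CH2Cl2, −20 °C
Reagents that add atoms: tert-butyl hydroperoxide, CC(C)(C)OO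
Why: Sharpless asymmetric epoxidation, which oxidises only the allylic alkene and with L‑(+)‑tartrate on a geraniol‑type E alcohol gives the (2S,3S) epoxide, fixing the future carbinol carbon as S.

Step 9
Reactants: 14 {(2S,3S)-3-methyl-3-[2-(2,6,6-trimethylcyclohex-1-en-1-yl)ethyl]oxiran-2-yl}methanol
Product: 15 (2R,3S)-2-(iodomethyl)-3-methyl-3-[2-(2,6,6-trimethylcyclohex-1-en-1-yl)ethyl]oxirane
Conditions: I2, PPh3, imidazole, Et2O/MeCN (3:1), 0 °C
Reagents that add atoms: iodine, II
Why: Appel‑type iodination of the primary alcohol under neutral buffered conditions that leave the epoxide closed (the C2 descriptor changes only because CH2I outranks C3).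

Step 10
Reactants: 15 (2R,3S)-2-(iodomethyl)-3-methyl-3-[2-(2,6,6-trimethylcyclohex-1-en-1-yl)ethyl]oxirane
Product: 16 (3S)-3-methyl-5-(2,6,6-trimethylcyclohex-1-en-1-yl)pent-1-en-3-ol (fragment A)
Conditions: Zn dust, EtOH, reflux; aq. NH4Cl
Reagents that add atoms: none
Why: Zinc‑mediated reductive ring opening (β‑elimination) of the 2,3‑epoxy iodide, where zinc inserts into the carbon–iodine bond and the epoxide oxygen leaves from C2, so the C3–O bond and its S configuration are untouched.

**Fragment B**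

Step 11
Reactants: 17 hex-5-en-1-yne
Product: 19 (2E)-3-methylhepta-2,6-dien-1-ol, via (E)-alkenyldimethylalane 18 (not isolated)
Conditions: Me3Al (2 equiv), Cp2ZrCl2 (0.25 equiv), CH2Cl2, 0 °C → rt; then (CH2O)n, 0 °C → rt; 1 M HCl
Reagents that add atoms: trimethylaluminium, C[Al](C)C; paraformaldehyde (as formaldehyde), C=O
Why: Negishi zirconium‑catalysed carboalumination, a syn addition of methyl and aluminium across the alkyne (the isolated alkene reacts far more slowly), followed by hydroxymethylation with retention to give only the E alcohol.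

Step 12
Reactants: 19 (2E)-3-methylhepta-2,6-dien-1-ol
Product: 20 [(2R,3R)-3-(but-3-en-1-yl)-3-methyloxiran-2-yl]methanol
Conditions: Ti(OiPr)4 (10 mol %), D-(−)-diethyl tartrate (12 mol %), t-BuOOH (2 equiv), 4 Å sieves, CH2Cl2, −20 °C
Reagents that add atoms: tert-butyl hydroperoxide, CC(C)(C)OO
Why: Sharpless asymmetric epoxidation with the unnatural tartrate, which gives the (2R,3R) epoxide and leaves the terminal alkene alone; C3 becomes the quaternary dioxane carbon.

Step 13
Reactants: 20 [(2R,3R)-3-(but-3-en-1-yl)-3-methyloxiran-2-yl]methanol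
Product: 21 (3R)-3-methylhept-6-ene-1,3-diol
Conditions: NaAlH2(OCH2CH2OMe)2, THF, 0 °C → rt
Reagents that add atoms: none
Why: Regioselective hydride opening of a 2,3‑epoxy alcohol, with hydride delivered from the O1‑bound aluminate to C2 so that the tertiary C3–O bond and its configuration are kept.

Step 14
Reactants: 21 (3R)-3-methylhept-6-ene-1,3-diol
Product: 23 (2R)-2-(but-3-en-1-yl)-2-methyloxetane, via primary monotosylate 22 (not isolated)
Conditions: n-BuLi (1.0 equiv), THF, 0 °C; TsCl (1.0 equiv); n-BuLi (1.05 equiv), 0 → 60 °C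
Reagents that add atoms: 4-methylbenzenesulfonyl chloride, Cc1ccc(cc1)S(Cl)(=O)=O (the tosyl group stays in intermediate 22 only)
Why: One‑pot monotosylation and intramolecular Williamson etherification (4‑exo‑tet), in which the tertiary alkoxide displaces the primary tosylate and the stereocentre keeps its C–O bond.

Step 15
Reactants: 23 (2R)-2-(but-3-en-1-yl)-2-methyloxetane
Product: 24 3-[(2R)-2-methyloxetan-2-yl]propanal
Conditions: O3, pyridine (3 equiv), CH2Cl2, −78 °C
Reagents that add atoms: ozone, [O-][O+]=O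
Why: Ozonolysis of the only alkene, with pyridine breaking down the carbonyl oxide in the flask so the aldehyde forms directly and the oxetane is untouched.

Step 16
Reactants: 24 3-[(2R)-2-methyloxetan-2-yl]propanal; 25 (E)-but-2-ene
Product: 29 (3R,4S)-4-methyl-1-[(2R)-2-methyloxetan-2-yl]hex-5-en-3-ol, via (E)-crotylpotassium 26 (not isolated), via (E)-crotyldiisopinocampheylborane 27 (not isolated), via borinate ester 28 (not isolated)
Conditions: 25, KOtBu, n-BuLi, THF, −78 → −45 °C; (−)-Ipc2BOMe [from (+)-α-pinene], −78 °C; BF3·OEt2 (1.0 equiv per boron); 24, −78 °C, 4 h; 3 M NaOH, 30% H2O2, rt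
Reagents that add atoms: (−)-B-methoxydiisopinocampheylborane, COB([C@@H]1C[C@@H]2C[C@H]([C@H]1C)C2(C)C)[C@@H]1C[C@@H]2C[C@H]([C@H]1C)C2(C)C (its boryl group stays in intermediates 27 and 28 only); KOtBu, CC(C)(C)[O-].[K+] (potassium stays in intermediate 26 only)
Why: Brown asymmetric crotylboration through a closed chair transition state, where the E‑crotyl geometry gives the anti methyl/hydroxyl pair and the isopinocampheyl groups from (+)-α-pinene direct attack to the si face of the aldehyde, giving the (3R,4S) alcohol.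

Step 17
Reactants: 29 (3R,4S)-4-methyl-1-[(2R)-2-methyloxetan-2-yl]hex-5-en-3-ol
Product: 30 (3R,4S)-4-methyl-1-[(2R)-2-methyloxetan-2-yl]hex-5-en-3-yl methanesulfonate
Conditions: MsCl, Et3N, CH2Cl2, 0 °C
Reagents that add atoms: methanesulfonyl chloride, CS(Cl)(=O)=O
Why: Sulfonylation with retention turns the carbinol into the leaving group for ring closure and stops it attacking the oxetane in the next step.

Step 18
Reactants: 30 (3R,4S)-4-methyl-1-[(2R)-2-methyloxetan-2-yl]hex-5-en-3-yl methanesulfonate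
Product: 31 (3S,6R,7S)-3-hydroperoxy-1-hydroxy-3,7-dimethylnon-8-en-6-yl methanesulfonate
Conditions: anhydrous H2O2 in Et2O (5 equiv), TMSOTf (0.2 equiv), Et2O, −78 → 0 °C
Reagents that add atoms: hydrogen peroxide, OO
Why: Lewis acid‑promoted SN2‑type perhydrolysis of the oxetane, in which H2O2 attacks the silylated oxetane at the tertiary carbon from the rear, inverting R to the S tertiary hydroperoxide and releasing the primary alcohol.

Step 19
Reactants: 31 (3S,6R,7S)-3-hydroperoxy-1-hydroxy-3,7-dimethylnon-8-en-6-yl methanesulfonate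
Product: 32 2-[(3S,6S)-6-[(2S)-but-3-en-2-yl]-3-methyl-1,2-dioxan-3-yl]ethan-1-ol
Conditions: KOtBu (1.1 equiv), 18-crown-6 (0.2 equiv), THF, 0 °C → rt
Reagents that add atoms: none
Why: Intramolecular Williamson‑type O‑alkylation (6‑exo‑tet SN2), in which the more acidic hydroperoxide is deprotonated in preference to the alcohol and displaces the mesylate with inversion, setting the ring CH carbon as S with its side chain cis to the ring methyl; E2 is the competing path.

Step 20
Reactants: 32 2-[(3S,6S)-6-[(2S)-but-3-en-2-yl]-3-methyl-1,2-dioxan-3-yl]ethan-1-ol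
Product: 34 (2R)-2-[(3S,6S)-6-(2-hydroxyethyl)-6-methyl-1,2-dioxan-3-yl]propanoic acid, via α-methyl aldehyde 33 (not isolated)
Conditions: O3, MeCN/H2O (9:1), 0 °C; N2 purge; NaClO2, NaH2PO4, 0 °C → rt
Reagents that add atoms: ozone, [O-][O+]=O; sodium chlorite, [Na+].[O-]Cl=O
Why: Ozonolysis in wet acetonitrile followed by chlorite (Pinnick‑type) oxidation in the same flask, which turns the vinyl group into the acid under buffered conditions that do not epimerise the α‑carbon or oxidise the primary alcohol or the peroxide (the descriptor becomes R only by priority change).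

Step 21
Reactants: 34 (2R)-2-[(3S,6S)-6-(2-hydroxyethyl)-6-methyl-1,2-dioxan-3-yl]propanoic acid
Product: 35 (2R)-2-[(3S,6S)-6-methyl-6-(2-oxoethyl)-1,2-dioxan-3-yl]propanoic acid
Conditions: Dess–Martin periodinane (1.3 equiv), CH2Cl2, 0 °C → rt; used at once
Reagents that add atoms: none
Why: Dess–Martin oxidation, a neutral to mildly acidic oxidation of the primary alcohol that avoids base‑induced opening of the β‑peroxy aldehyde.

Step 22
Reactants: 35 (2R)-2-[(3S,6S)-6-methyl-6-(2-oxoethyl)-1,2-dioxan-3-yl]propanoic acid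
Product: 36 (2R)-2-[(3S,6S)-6-methyl-6-(prop-2-en-1-yl)-1,2-dioxan-3-yl]propanoic acid (fragment B)
Conditions: Ph3PCH3Br (3.5 equiv), KN(SiMe3)2 (3.3 equiv), THF, 0 °C; then 35, −78 → 0 °C; aq. NaH2PO4
Reagents that add atoms: methyltriphenylphosphonium bromide, C[P+](c1ccccc1)(c1ccccc1)c1ccccc1.[Br-]
Why: Wittig methylenation, where the first equivalent of ylide forms the inert carboxylate and carbonyl addition at −78 °C outruns enolisation of the aldehyde, giving the terminal allyl group.

**Coupling**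

Step 23
Reactants: 16 (3S)-3-methyl-5-(2,6,6-trimethylcyclohex-1-en-1-yl)pent-1-en-3-ol (2.5 equiv); 36 (2R)-2-[(3S,6S)-6-methyl-6-(prop-2-en-1-yl)-1,2-dioxan-3-yl]propanoic acid
Product: 37 (2R)-2-[(3S,6S)-6-[(2E,4S)-4-hydroxy-4-methyl-6-(2,6,6-trimethylcyclohex-1-en-1-yl)hex-2-en-1-yl]-6-methyl-1,2-dioxan-3-yl]propanoic acid (target)
Conditions: second-generation Hoveyda–Grubbs catalyst RuCl2(H2IMes)(=CH–C6H4-2-OiPr) (10 mol %), CH2Cl2, 40 °C, open to argon flow
Reagents that add atoms: none
Why: Olefin cross‑metathesis between the fast‑reacting allyl group and the hindered tertiary allylic alcohol, which does not homodimerise and gives the E alkene for steric reasons, while the tetrasubstituted ring alkene, the peroxide and the free acid are tolerated.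

## Compound list

1 | 2-methylcyclohexanone (racemic) | CC1CCCCC1=O | starting material
2 | lithium 6-methylcyclohex-1-en-1-olate (not isolated) | [Li+].[O-]C1=CCCCC1C | intermediate
3 | 2,6-dimethylcyclohexanone (cis/trans mixture) | CC1CCCC(C)C1=O | intermediate
4 | lithium 2,6-dimethylcyclohex-1-en-1-olate (not isolated) | [Li+].[O-]C1=C(C)CCCC1C | intermediate
5 | 2,2,6-trimethylcyclohexanone (racemic) | CC1CCCC(C)(C)C1=O | intermediate
6 | lithium 2,6,6-trimethylcyclohex-1-en-1-olate (not isolated) | [Li+].[O-]C1=C(C)CCCC1(C)C | intermediate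
7 | 2,6,6-trimethylcyclohex-1-en-1-yl trifluoromethanesulfonate | CC1=C(OS(=O)(=O)C(F)(F)F)C(C)(C)CCC1 | intermediate
8 | (2E)-3-methylpent-2-en-4-yn-1-ol | C#C/C(C)=C/CO | starting material
9 | tert-butyldimethyl{[(2E)-3-methylpent-2-en-4-yn-1-yl]oxy}silane | C#C/C(C)=C/CO[Si](C)(C)C(C)(C)C | intermediate
10 | tert-butyldimethyl{[(2E)-3-methylpenta-2,4-dien-1-yl]oxy}silane | C=C/C(C)=C/CO[Si](C)(C)C(C)(C)C | intermediate
11 | 9-[(3E)-5-{[tert-butyl(dimethyl)silyl]oxy}-3-methylpent-3-en-1-yl]-9-borabicyclo[3.3.1]nonane (not isolated) | B1(CC/C(C)=C/CO[Si](C)(C)C(C)(C)C)C2CCCC1CCC2 | intermediate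
12 | tert-butyldimethyl{[(2E)-3-methyl-5-(2,6,6-trimethylcyclohex-1-en-1-yl)pent-2-en-1-yl]oxy}silane | CC1=C(CC/C(C)=C/CO[Si](C)(C)C(C)(C)C)C(C)(C)CCC1 | intermediate
13 | (2E)-3-methyl-5-(2,6,6-trimethylcyclohex-1-en-1-yl)pent-2-en-1-ol | CC1=C(CC/C(C)=C/CO)C(C)(C)CCC1 | intermediate
14 | {(2S,3S)-3-methyl-3-[2-(2,6,6-trimethylcyclohex-1-en-1-yl)ethyl]oxiran-2-yl}methanol | OC[C@@H]1O[C@@]1(C)CCC1=C(C)CCCC1(C)C | intermediate
15 | (2R,3S)-2-(iodomethyl)-3-methyl-3-[2-(2,6,6-trimethylcyclohex-1-en-1-yl)ethyl]oxirane | IC[C@@H]1O[C@@]1(C)CCC1=C(C)CCCC1(C)C | intermediate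
16 | (3S)-3-methyl-5-(2,6,6-trimethylcyclohex-1-en-1-yl)pent-1-en-3-ol (fragment A) | CC1=C(CC[C@](C)(O)C=C)C(C)(C)CCC1 | intermediate
17 | hex-5-en-1-yne | C#CCCC=C | starting material
18 | dimethyl[(1E)-2-methylhexa-1,5-dien-1-yl]alumane (not isolated) | C=CCC/C(C)=C/[Al](C)C | intermediate
19 | (2E)-3-methylhepta-2,6-dien-1-ol | C=CCC/C(C)=C/CO | intermediate
20 | [(2R,3R)-3-(but-3-en-1-yl)-3-methyloxiran-2-yl]methanol | OC[C@H]1O[C@]1(C)CCC=C | intermediate
21 | (3R)-3-methylhept-6-ene-1,3-diol | OCC[C@](C)(O)CCC=C | intermediate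
22 | (3R)-3-hydroxy-3-methylhept-6-en-1-yl 4-methylbenzenesulfonate (not isolated) | Cc1ccc(cc1)S(=O)(=O)OCC[C@](C)(O)CCC=C | intermediate
23 | (2R)-2-(but-3-en-1-yl)-2-methyloxetane | C=CCC[C@]1(C)CCO1 | intermediate
24 | 3-[(2R)-2-methyloxetan-2-yl]propanal | O=CCC[C@]1(C)CCO1 | intermediate
25 | (E)-but-2-ene | C/C=C/C | starting material
26 | (E)-but-2-en-1-ylpotassium (not isolated) | C/C=C/[CH2-].[K+] | intermediate
27 | [(2E)-but-2-en-1-yl]bis[(1R,2S,3R,5R)-2,6,6-trimethylbicyclo[3.1.1]heptan-3-yl]borane (not isolated) | C/C=C/CB([C@@H]1C[C@@H]2C[C@H]([C@H]1C)C2(C)C)[C@@H]1C[C@@H]2C[C@H]([C@H]1C)C2(C)C | intermediate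
28 | (3R,4S)-4-methyl-1-[(2R)-2-methyloxetan-2-yl]hex-5-en-3-yl diisopinocampheylborinate (not isolated) | C=C[C@H](C)[C@H](OB([C@@H]1C[C@@H]2C[C@H]([C@H]1C)C2(C)C)[C@@H]1C[C@@H]2C[C@H]([C@H]1C)C2(C)C)CC[C@]1(C)CCO1 | intermediate
29 | (3R,4S)-4-methyl-1-[(2R)-2-methyloxetan-2-yl]hex-5-en-3-ol | C=C[C@H](C)[C@H](O)CC[C@]1(C)CCO1 | intermediate
30 | (3R,4S)-4-methyl-1-[(2R)-2-methyloxetan-2-yl]hex-5-en-3-yl methanesulfonate | C=C[C@H](C)[C@H](OS(C)(=O)=O)CC[C@]1(C)CCO1 | intermediate
31 | (3S,6R,7S)-3-hydroperoxy-1-hydroxy-3,7-dimethylnon-8-en-6-yl methanesulfonate | C=C[C@H](C)[C@H](OS(C)(=O)=O)CC[C@](C)(OO)CCO | intermediate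
32 | 2-[(3S,6S)-6-[(2S)-but-3-en-2-yl]-3-methyl-1,2-dioxan-3-yl]ethan-1-ol | C=C[C@H](C)[C@@H]1CC[C@@](C)(CCO)OO1 | intermediate
33 | (2R)-2-[(3S,6S)-6-(2-hydroxyethyl)-6-methyl-1,2-dioxan-3-yl]propanal (not isolated) | O=C[C@H](C)[C@@H]1CC[C@@](C)(CCO)OO1 | intermediate
34 | (2R)-2-[(3S,6S)-6-(2-hydroxyethyl)-6-methyl-1,2-dioxan-3-yl]propanoic acid | OC(=O)[C@H](C)[C@@H]1CC[C@@](C)(CCO)OO1 | intermediate
35 | (2R)-2-[(3S,6S)-6-methyl-6-(2-oxoethyl)-1,2-dioxan-3-yl]propanoic acid | OC(=O)[C@H](C)[C@@H]1CC[C@@](C)(CC=O)OO1 | intermediate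
36 | (2R)-2-[(3S,6S)-6-methyl-6-(prop-2-en-1-yl)-1,2-dioxan-3-yl]propanoic acid (fragment B) | OC(=O)[C@H](C)[C@@H]1CC[C@@](C)(CC=C)OO1 | intermediate
37 | (2R)-2-[(3S,6S)-6-[(2E,4S)-4-hydroxy-4-methyl-6-(2,6,6-trimethylcyclohex-1-en-1-yl)hex-2-en-1-yl]-6-methyl-1,2-dioxan-3-yl]propanoic acid | CC1=C(CC[C@](C)(O)/C=C/C[C@]2(C)CC[C@@H]([C@@H](C)C(=O)O)OO2)C(C)(C)CCC1 | target

## Step count and risks

Total step count: 23.
Longest linear sequence: 13 steps (17 → 37: steps 11 to 22, then step 23). The fragment A branch is 8 steps plus the coupling.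

Three steps most likely to fail:

**Step 6 (B‑alkyl Suzuki coupling on the doubly flanked, tetrasubstituted triflate).** Oxidative addition and transmetalation may be too slow, so that protodeboronation wins. The fallback makes the ring the nucleophile instead; it sets out from ketone 5 and from borane 11 and comes back at 12. Ketone 5 is condensed with 2,4,6-triisopropylbenzenesulfonylhydrazide (MeOH, cat. HCl) to give 2,2,6-trimethylcyclohexanone 2,4,6-triisopropylbenzenesulfonylhydrazone F1. A Shapiro reaction (s-BuLi 2.2 equiv, THF/TMEDA, −78 → 0 °C) then gives (2,6,6-trimethylcyclohex-1-en-1-yl)lithium F2. Borane 11 is cleaved with I2/NaOMe to the primary iodide tert-butyl{[(2E)-5-iodo-3-methylpent-2-en-1-yl]oxy}dimethylsilane F3. F2 is alkylated with F3 (THF/HMPA, −78 → 0 °C) to give 12.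

**Step 18 (H2O2 opening of the tertiary oxetane).** Risks are low conversion, ionisation with loss of configuration, or capture of the cation by the vinyl group. Loss of configuration here would give a separable C‑6 diastereomer of 32 rather than a racemate. The fallback reverses the roles of the two carbons; it sets out from mesylate 30 and comes back at 32, replacing steps 18 and 19. Mesylate 30 is displaced with inversion by 2-methoxyprop-2-yl hydroperoxide (CsOH·H2O, DMF) to give the peroxyketal (2R)-2-{(3S,4S)-3-[(2-methoxypropan-2-yl)peroxy]-4-methylhex-5-en-1-yl}-2-methyloxetane F4. Aqueous acetic acid frees the secondary hydroperoxide (2R)-2-[(3S,4S)-3-hydroperoxy-4-methylhex-5-en-1-yl]-2-methyloxetane F5. Catalytic TMSOTf (CH2Cl2, −78 → −20 °C) then lets the tethered hydroperoxide open the oxetane 6‑exo with inversion at the tertiary carbon, giving 32. The weak point of this fallback is the intermolecular SN2 at the branched mesylate.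

**Step 22 (Wittig methylenation of the β‑peroxy aldehyde).** The basic ylide may enolise the aldehyde and open the peroxide by E1cB. The fallback is a two‑stage Peterson olefination that avoids a basic elimination; it sets out from aldehyde 35 and comes back at 36. Aldehyde 35 is treated with the weakly basic cerium reagent from Me3SiCH2MgCl and CeCl3 (3 equiv, THF, −78 °C; the first equivalent forms the carboxylate) to give the β‑hydroxysilane (2R)-2-{(3S,6S)-6-[2-hydroxy-3-(trimethylsilyl)propyl]-6-methyl-1,2-dioxan-3-yl}propanoic acid F6 as a mixture of carbinol epimers. Catalytic H2SO4 in THF at 0 °C then eliminates trimethylsilanol to give 36.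

Further compounds
F1 | step 6 | 2,2,6-trimethylcyclohexanone 2,4,6-triisopropylbenzenesulfonylhydrazone | CC1CCCC(C)(C)C1=NNS(=O)(=O)c1c(C(C)C)cc(C(C)C)cc1C(C)C
F2 | step 6 | (2,6,6-trimethylcyclohex-1-en-1-yl)lithium | [Li]C1=C(C)CCCC1(C)C
F3 | step 6 | tert-butyl{[(2E)-5-iodo-3-methylpent-2-en-1-yl]oxy}dimethylsilane | ICC/C(C)=C/CO[Si](C)(C)C(C)(C)C
F4 | step 18 | (2R)-2-{(3S,4S)-3-[(2-methoxypropan-2-yl)peroxy]-4-methylhex-5-en-1-yl}-2-methyloxetane | C=C[C@H](C)[C@@H](OOC(C)(C)OC)CC[C@]1(C)CCO1
F5 | step 18 | (2R)-2-[(3S,4S)-3-hydroperoxy-4-methylhex-5-en-1-yl]-2-methyloxetane | C=C[C@H](C)[C@@H](OO)CC[C@]1(C)CCO1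
F6 | step 22 | (2R)-2-{(3S,6S)-6-[2-hydroxy-3-(trimethylsilyl)propyl]-6-methyl-1,2-dioxan-3-yl}propanoic acid (both carbinol epimers) | OC(=O)[C@H](C)[C@@H]1CC[C@@](C)(CC(O)C[Si](C)(C)C)OO1
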